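**Plan**

- Retrosynthetic cuts: the five O–benzyl bonds; the C4 ketone back to a carbinol; C3–C8'' (dihydrofuran ring); C2–aryl of ring B (conjugate arylation of a 2-aryloxychromone); C2–O7'' (phenoxide addition–elimination on a 2-sulfonylchromone); in the flavan half C2''–aryl (conjugate arylation of a chromone) and the C4'' oxygen.
- Forward order: chromone → flavanone → flavan phenol (benzo ring D, pyran ring F, aryl ring E); second chromone (rings A and C); aryl ether between the halves; ketal carbon C2 with ring B; silyl enol ether; the dihydrofuran ring closes last; then oxidation and hydrogenolysis.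
- Stereochemistry: C2'' from a palladium/(S)-t-BuPyOx conjugate arylation; ketal carbon C2 from the same reaction type with the (R) ligand; C3 by relay from C2 in the ring closure, where only the cis fusion is possible.
- Enabling feature: the ketal oxygen O7'' on C2 holds C8'' of ring D in a 1,5 relation to C3 of the C3=C4 enol ether in ring C, so a C8'' radical closes 5-exo-trig on the O7'' face.
- Logic: the fused bis-aryl ketal is a kinetic isomer that acid or base would open to a benzofuran or a flavone. C2 is therefore made by C–C bond formation, the ring is closed under neutral radical conditions without a C3 enolate, and the C4 ketone appears only at the end.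

Key step: step 13

Assumption: the facial sense of the t-BuPyOx ligands in steps 4 and 11 is taken by analogy with simple chromones (S ligand giving 2R at a C2–H flavanone); if it proves opposite, the antipodal ligands are exchanged.

Atoms of the flavan half carry double primes. The CIP descriptors were worked out by hand and the SMILES are definitive.

**Step 1**
Reactants: 1 1-(2,4,6-trihydroxyphenyl)ethan-1-one
Product: 2 1-[2,6-dihydroxy-4-(triisopropylsilyloxy)phenyl]ethan-1-one
Conditions: TIPSCl (1.05 equiv), imidazole, DMF, 0 °C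
Reagents that add atoms: triisopropylsilyl chloride CC(C)[Si](Cl)(C(C)C)C(C)C
Why: The para hydroxyl is the only one that is neither hydrogen-bonded to the ketone nor flanked by the acyl group, so the bulky silyl chloride should silylate it selectively (phenol O-silylation).

**Step 2**
Reactants: 2 1-[2,6-dihydroxy-4-(triisopropylsilyloxy)phenyl]ethan-1-one
Product: 3 1-[2-(benzyloxy)-6-hydroxy-4-(triisopropylsilyloxy)phenyl]ethan-1-one
Conditions: BnOH, PPh3, DIAD, THF, 0 °C → rt
Reagents that add atoms: benzyl alcohol OCc1ccccc1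
Why: Mitsunobu etherification of one of the two equivalent ortho phenols should stop at the mono-ether because the remaining phenol is locked in a hydrogen bond to the ketone, and the neutral conditions spare the aryl silyl ether.

**Step 3**
Reactants: 3 1-[2-(benzyloxy)-6-hydroxy-4-(triisopropylsilyloxy)phenyl]ethan-1-one
Product: 5 5-(benzyloxy)-7-(triisopropylsilyloxy)-4H-chromen-4-one, via enaminone 4 (not isolated)
Conditions: Me2NCH(OMe)2, PhMe, 90 °C; then TsOH·H2O, CH2Cl2, rt
Reagents that add atoms: N,N-dimethylformamide dimethyl acetal COC(OC)N(C)C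
Why: Enaminone formation at the acetyl group followed by acid-promoted addition–elimination of the chelated phenol is the standard chromone annulation of 2-hydroxyacetophenones.

**Step 4**
Reactants: 5 5-(benzyloxy)-7-(triisopropylsilyloxy)-4H-chromen-4-one; 6 [4-(benzyloxy)phenyl]boronic acid
Product: 7 (2R)-5-(benzyloxy)-2-[4-(benzyloxy)phenyl]-7-(triisopropylsilyloxy)chroman-4-one
Conditions: Pd(OCOCF3)2 (5 mol%), (S)-t-BuPyOx (6 mol%), NH4PF6 (30 mol%), H2O (5 equiv), ClCH2CH2Cl, 60 °C
Reagents that add atoms: none
Why: Enantioselective conjugate addition of an arylboronic acid to a chromone under cationic divalent palladium/pyridine–oxazoline catalysis is established, the ligand choosing the face of aryl transfer to C2 (2R expected), and the weakly acidic medium avoids ring-opening racemisation of the flavanone.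

**Step 5**
Reactants: 7 (2R)-5-(benzyloxy)-2-[4-(benzyloxy)phenyl]-7-(triisopropylsilyloxy)chroman-4-one
Product: 9 (2R)-5-(benzyloxy)-2-[4-(benzyloxy)phenyl]-7-(triisopropylsilyloxy)chromane, via flavan-4-ol 8 (not isolated)
Conditions: NaBH4, THF/MeOH, 0 °C; then Et3SiH, CF3CO2H, CH2Cl2, −20 → 0 °C
Reagents that add atoms: none
Why: Hydride reduction followed by ionic hydrogenation of the flavan-4-ol, whose C4 cation is stabilised by the ortho and para ring oxygens, should remove the carbonyl without touching C2'' or the benzyl and silyl ethers.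

**Step 6**
Reactants: 9 (2R)-5-(benzyloxy)-2-[4-(benzyloxy)phenyl]-7-(triisopropylsilyloxy)chromane
Product: 10 (2R)-5-(benzyloxy)-2-[4-(benzyloxy)phenyl]-8-bromo-7-(triisopropylsilyloxy)chromane
Conditions: NBS (1.0 equiv), CH2Cl2, −78 °C
Reagents that add atoms: N-bromosuccinimide O=C1CCC(=O)N1Br
Why: Electrophilic bromination of 5,7-di-O-protected flavans is known to favour C8 (para to O5, between O7 and the ring oxygen) over C6 and over the less activated aryl ring.

**Step 7**
Reactants: 10 (2R)-5-(benzyloxy)-2-[4-(benzyloxy)phenyl]-8-bromo-7-(triisopropylsilyloxy)chromane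
Product: 11 (2R)-5-(benzyloxy)-2-[4-(benzyloxy)phenyl]-8-bromochroman-7-ol
Conditions: Bu4NF, AcOH, THF, 0 °C
Reagents that add atoms: none
Why: Fluoride cleaves the aryl silyl ether selectively and frees only the C7'' phenol while the benzyl ethers and the aryl bromide stay.

**Step 8**
Reactants: 12 1-[2,4-bis(benzyloxy)-6-hydroxyphenyl]ethan-1-one
Product: 14 5,7-bis(benzyloxy)-2-(methylsulfanyl)-4H-chromen-4-one, via thione 13 (not isolated)
Conditions: KOtBu, CS2, THF, 0 °C → rt; aq. H2SO4; then MeI, K2CO3, acetone, rt
Reagents that add atoms: carbon disulfide S=C=S; iodomethane CI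
Why: Claisen-type dithiocarboxylation of the acetophenone enolate, closure of the phenol onto the dithioate with loss of hydrogen sulfide and S-methylation of the 2-thioxo compound is the established entry to 2-(alkylsulfanyl)chromones.

**Step 9**
Reactants: 14 5,7-bis(benzyloxy)-2-(methylsulfanyl)-4H-chromen-4-one
Product: 15 5,7-bis(benzyloxy)-2-(methylsulfonyl)-4H-chromen-4-one
Conditions: mCPBA (2.2 equiv), CH2Cl2, 0 °C → rt
Reagents that add atoms: 3-chloroperoxybenzoic acid OOC(=O)c1cccc(Cl)c1
Why: Sulfide-to-sulfone oxidation turns C2 of the chromone into a strong addition–elimination electrophile.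

**Step 10**
Reactants: 11 (2R)-5-(benzyloxy)-2-[4-(benzyloxy)phenyl]-8-bromochroman-7-ol; 15 5,7-bis(benzyloxy)-2-(methylsulfonyl)-4H-chromen-4-one
Product: 16 5,7-bis(benzyloxy)-2-{[(2R)-5-(benzyloxy)-2-[4-(benzyloxy)phenyl]-8-bromochroman-7-yl]oxy}-4H-chromen-4-one
Conditions: K2CO3, MeCN, rt → 40 °C
Reagents that add atoms: none
Why: The phenoxide of 11 adds to C2 of the sulfonylchromone and expels methanesulfinate (vinylogous nucleophilic substitution, as used for 2-amino- and 2-aryloxychromones), which installs the O7''–C2 bond with no stereochemical issue.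

**Step 11**
Reactants: 16 5,7-bis(benzyloxy)-2-{[(2R)-5-(benzyloxy)-2-[4-(benzyloxy)phenyl]-8-bromochroman-7-yl]oxy}-4H-chromen-4-one; 6 [4-(benzyloxy)phenyl]boronic acid
Product: 17 (2R)-5,7-bis(benzyloxy)-2-[4-(benzyloxy)phenyl]-2-{[(2R)-5-(benzyloxy)-2-[4-(benzyloxy)phenyl]-8-bromochroman-7-yl]oxy}chroman-4-one
Conditions: Pd(OCOCF3)2 (10 mol%), (R)-t-BuPyOx (12 mol%), NH4PF6 (30 mol%), H2O (5 equiv), ClCH2CH2Cl, 40 °C
Reagents that add atoms: none
Why: Proposed new method: the closest known reaction type is the enantioselective conjugate addition of arylboronic acids to chromones and 2-alkylchromones under cationic divalent palladium/pyridine–oxazoline catalysis, and here the 2-substituent is an aryloxy group, so syn aryl-palladation (aryl to the electrophilic C2, palladium to C3) would create the mixed bis-aryl ketal carbon by C–C bond formation with the ligand choosing the enone face (the R ligand because ring B must enter the face opposite to that used in step 4), while in the C-bound enolate palladium is cis to the new aryl group, hence trans to the exocyclic aryloxy group and not syn-coplanar with the ring C2–O1 bond, so that syn β-oxygen elimination is geometrically denied, protonolysis by water should release ketone 17 before either C2 oxygen can leave, and the aryl bromide is inert to divalent palladium.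

**Step 12**
Reactants: 17 (2R)-5,7-bis(benzyloxy)-2-[4-(benzyloxy)phenyl]-2-{[(2R)-5-(benzyloxy)-2-[4-(benzyloxy)phenyl]-8-bromochroman-7-yl]oxy}chroman-4-one
Product: 18 (2R)-5,7-bis(benzyloxy)-2-[4-(benzyloxy)phenyl]-2-{[(2R)-5-(benzyloxy)-2-[4-(benzyloxy)phenyl]-8-bromochroman-7-yl]oxy}-4-[(tert-butyldimethylsilyl)oxy]-2H-chromene
Conditions: TBSOTf (1.05 equiv), Et3N (2.5 equiv), CH2Cl2, −78 °C; filtration through basic Al2O3
Reagents that add atoms: tert-butyldimethylsilyl trifluoromethanesulfonate CC(C)(C)[Si](C)(C)OS(=O)(=O)C(F)(F)F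
Why: Soft enolisation (O-silylation of the ketone, then deprotonation of the silyloxocarbenium ion by the amine) should give the silyl enol ether without ever forming a free C3 enolate that could expel a C2 oxygen.

**Step 13**
Reactants: 18 (2R)-5,7-bis(benzyloxy)-2-[4-(benzyloxy)phenyl]-2-{[(2R)-5-(benzyloxy)-2-[4-(benzyloxy)phenyl]-8-bromochroman-7-yl]oxy}-4-[(tert-butyldimethylsilyl)oxy]-2H-chromene
Product: 20 penta-O-benzyl C4 carbinol of the target skeleton (2S,3S,2''R; cis-fused dihydrofuran ring; C4 epimer mixture), via silyl ether 19 (not isolated)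
Conditions: Bu3SnH (slow addition), AIBN, PhMe, 80 °C; then Bu4NF, AcOH, THF, rt
Reagents that add atoms: none
Why: The tributyltin radical abstracts the C8'' bromine, the aryl σ-radical adds to C3 of the C3=C4 silyl enol ether, the α-silyloxy benzylic radical at C4 takes hydrogen from Bu3SnH, and fluoride then cleaves the C4 silyl ether and precipitates the tin as Bu3SnF. The closest known reaction type is the reductive aryl radical cyclisation of ortho-haloaryl allyl ethers to 3-substituted 2,3-dihydrobenzofurans, here with a cyclic enol ether as acceptor. One ring closes, the dihydrofuran ring (C8'', C7'', O7'', C2, C3), in the 5-exo-trig mode, C4 staying outside the new ring. C3 is the new stereocentre that counts: the two-atom O7''–C2 tether lets C8'' reach C3 only on the face of ring C that carries O7'', so the cis ring fusion and with it the C3 configuration are dictated by the catalyst-set ketal carbon C2, while C4 arises as a mixture that step 14 erases. The step needs ring closure to outrun direct reduction of the aryl radical, ipso attack on ring B and 6-endo attack at C4, and the intrinsically fast 5-exo closure onto an electron-rich alkene, slow addition of the stannane and a bromine placed only at C8'' secure this. Because the medium is neutral and no C3 enolate is formed, the mixed ketal can neither open by retro-oxa-Michael reaction nor aromatise to a benzofuran or flavone.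

**Step 14**
Reactants: 20 penta-O-benzyl C4 carbinol of the target skeleton
Product: 21 penta-O-benzyl ether of the target (2S,3S,2''R)
Conditions: Dess–Martin periodinane, NaHCO3, CH2Cl2, 0 °C → rt
Reagents that add atoms: none
Why: Buffered Dess–Martin oxidation of the benzylic C4 carbinol should give the aryl ketone under near-neutral conditions that neither enolise C3 nor ionise the ketal.

**Step 15**
Reactants: 21 penta-O-benzyl ether of the target
Product: 22 target: (2S,3S)-5,7-dihydroxy-2-(4-hydroxyphenyl)chroman-4-one joined through C2–O–C7'' and C3–C8'' to (2''R)-5''-hydroxy-2''-(4-hydroxyphenyl)chromane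
Conditions: H2 (1 atm), Pd/C, THF/MeOH, rt
Reagents that add atoms: none
Why: Neutral hydrogenolysis of the five benzyl ethers is the usual deprotection of bis-aryl ketal polyphenols and should leave the ketal, the hydrogen-bonded aryl ketone and the three stereocentres untouched.

**Compound list**

1 | 1-(2,4,6-trihydroxyphenyl)ethan-1-one | CC(=O)c1c(O)cc(O)cc1O | starting material
2 | 1-[2,6-dihydroxy-4-(triisopropylsilyloxy)phenyl]ethan-1-one | CC(=O)c1c(O)cc(O[Si](C(C)C)(C(C)C)C(C)C)cc1O | intermediate
3 | 1-[2-(benzyloxy)-6-hydroxy-4-(triisopropylsilyloxy)phenyl]ethan-1-one | CC(=O)c1c(O)cc(O[Si](C(C)C)(C(C)C)C(C)C)cc1OCc1ccccc1 | intermediate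
4 | (E)-1-[2-(benzyloxy)-6-hydroxy-4-(triisopropylsilyloxy)phenyl]-3-(dimethylamino)prop-2-en-1-one | CN(C)/C=C/C(=O)c1c(O)cc(O[Si](C(C)C)(C(C)C)C(C)C)cc1OCc1ccccc1 | intermediate
5 | 5-(benzyloxy)-7-(triisopropylsilyloxy)-4H-chromen-4-one | O=c1ccoc2cc(O[Si](C(C)C)(C(C)C)C(C)C)cc(OCc3ccccc3)c12 | intermediate
6 | [4-(benzyloxy)phenyl]boronic acid | OB(O)c1ccc(OCc2ccccc2)cc1 | starting material
7 | (2R)-5-(benzyloxy)-2-[4-(benzyloxy)phenyl]-7-(triisopropylsilyloxy)chroman-4-one | O=C1C[C@H](c2ccc(OCc3ccccc3)cc2)Oc2cc(O[Si](C(C)C)(C(C)C)C(C)C)cc(OCc3ccccc3)c12 | intermediate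
8 | (2R)-5-(benzyloxy)-2-[4-(benzyloxy)phenyl]-7-(triisopropylsilyloxy)chroman-4-ol (C4 epimer mixture) | OC1C[C@H](c2ccc(OCc3ccccc3)cc2)Oc2cc(O[Si](C(C)C)(C(C)C)C(C)C)cc(OCc3ccccc3)c12 | intermediate
9 | (2R)-5-(benzyloxy)-2-[4-(benzyloxy)phenyl]-7-(triisopropylsilyloxy)chromane | CC(C)[Si](Oc1cc(OCc2ccccc2)c2CC[C@H](c3ccc(OCc4ccccc4)cc3)Oc2c1)(C(C)C)C(C)C | intermediate
10 | (2R)-5-(benzyloxy)-2-[4-(benzyloxy)phenyl]-8-bromo-7-(triisopropylsilyloxy)chromane | CC(C)[Si](Oc1cc(OCc2ccccc2)c2CC[C@H](c3ccc(OCc4ccccc4)cc3)Oc2c1Br)(C(C)C)C(C)C | intermediate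
11 | (2R)-5-(benzyloxy)-2-[4-(benzyloxy)phenyl]-8-bromochroman-7-ol | Oc1cc(OCc2ccccc2)c2CC[C@H](c3ccc(OCc4ccccc4)cc3)Oc2c1Br | intermediate
12 | 1-[2,4-bis(benzyloxy)-6-hydroxyphenyl]ethan-1-one | CC(=O)c1c(O)cc(OCc2ccccc2)cc1OCc1ccccc1 | starting material
13 | 5,7-bis(benzyloxy)-4-hydroxy-2H-chromene-2-thione | OC1=CC(=S)Oc2cc(OCc3ccccc3)cc(OCc3ccccc3)c12 | intermediate
14 | 5,7-bis(benzyloxy)-2-(methylsulfanyl)-4H-chromen-4-one | CSc1cc(=O)c2c(OCc3ccccc3)cc(OCc3ccccc3)cc2o1 | intermediate
15 | 5,7-bis(benzyloxy)-2-(methylsulfonyl)-4H-chromen-4-one | CS(=O)(=O)c1cc(=O)c2c(OCc3ccccc3)cc(OCc3ccccc3)cc2o1 | intermediate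
16 | 5,7-bis(benzyloxy)-2-{[(2R)-5-(benzyloxy)-2-[4-(benzyloxy)phenyl]-8-bromochroman-7-yl]oxy}-4H-chromen-4-one | O=c1cc(Oc2cc(OCc3ccccc3)c3CC[C@H](c4ccc(OCc5ccccc5)cc4)Oc3c2Br)oc2cc(OCc3ccccc3)cc(OCc3ccccc3)c12 | intermediate
17 | (2R)-5,7-bis(benzyloxy)-2-[4-(benzyloxy)phenyl]-2-{[(2R)-5-(benzyloxy)-2-[4-(benzyloxy)phenyl]-8-bromochroman-7-yl]oxy}chroman-4-one (mixed bis-aryl ketal at C2) | O=C1C[C@](c2ccc(OCc3ccccc3)cc2)(Oc2cc(OCc3ccccc3)c3CC[C@H](c4ccc(OCc5ccccc5)cc4)Oc3c2Br)Oc2cc(OCc3ccccc3)cc(OCc3ccccc3)c12 | intermediate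
18 | (2R)-5,7-bis(benzyloxy)-2-[4-(benzyloxy)phenyl]-2-{[(2R)-5-(benzyloxy)-2-[4-(benzyloxy)phenyl]-8-bromochroman-7-yl]oxy}-4-[(tert-butyldimethylsilyl)oxy]-2H-chromene | CC(C)(C)[Si](C)(C)OC1=C[C@](c2ccc(OCc3ccccc3)cc2)(Oc2cc(OCc3ccccc3)c3CC[C@H](c4ccc(OCc5ccccc5)cc4)Oc3c2Br)Oc2cc(OCc3ccccc3)cc(OCc3ccccc3)c12 | intermediate
19 | C4 tert-butyldimethylsilyl ether of 20 (2S,3S,2''R; cis-fused; C4 epimer mixture; the ketal carbon is unchanged from 18, its descriptor becomes S only because bromine is lost) | CC(C)(C)[Si](C)(C)OC1c2c(OCc9ccccc9)cc(OCc9ccccc9)cc2O[C@@]2(c3ccc(OCc9ccccc9)cc3)Oc3cc(OCc9ccccc9)c4c(c3[C@@H]12)O[C@@H](c1ccc(OCc9ccccc9)cc1)CC4 | intermediate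
20 | penta-O-benzyl ether of the target skeleton with C4 as CH(OH) (2S,3S,2''R; C4 epimer mixture) | OC1c2c(OCc9ccccc9)cc(OCc9ccccc9)cc2O[C@@]2(c3ccc(OCc9ccccc9)cc3)Oc3cc(OCc9ccccc9)c4c(c3[C@@H]12)O[C@@H](c1ccc(OCc9ccccc9)cc1)CC4 | intermediate
21 | penta-O-benzyl ether of the target (2S,3S,2''R) | O=C1c2c(OCc9ccccc9)cc(OCc9ccccc9)cc2O[C@@]2(c3ccc(OCc9ccccc9)cc3)Oc3cc(OCc9ccccc9)c4c(c3[C@@H]12)O[C@@H](c1ccc(OCc9ccccc9)cc1)CC4 | intermediate
22 | (2S,3S)-5,7-dihydroxy-2-(4-hydroxyphenyl)chroman-4-one linked C2–O–C7'' and C3–C8'' to (2''R)-5''-hydroxy-2''-(4-hydroxyphenyl)chromane (cis-fused ketal) | O=C1c2c(O)cc(O)cc2O[C@@]2(c3ccc(O)cc3)Oc3cc(O)c4c(c3[C@@H]12)O[C@@H](c1ccc(O)cc1)CC4 | target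

**Step count and risks**

Total step count: 15. Longest linear sequence: 13 (steps 1–7, then 10–15).

Steps most likely to fail:

Step 11 (Proposed new method). The palladium enolate may lose the aryloxy group, or the new ketal may ionise in the weakly acidic medium, either way ending in addition–elimination to a flavone; facial selectivity on the hindered 2-aryloxychromone may also be poor. The fallback sets out from 16 and uses known chemistry: copper-catalysed conjugate addition of 4-(benzyloxy)phenylmagnesium bromide (CuBr·SMe2, THF, −78 °C) in the presence of TBSCl and HMPA, the chlorosilane-assisted cuprate addition long used on chromones. It traps the enolate as it forms and gives silyl enol ether 18 directly, without acid or a free enolate, but without control at C2. Compound 18 is then accompanied by its C2 epimer, the (2S)-configured silyl enol ether F1. The two are diastereomers through the flavan centre and are separated by chromatography on base-washed silica. The fallback comes back to the route at 18, and step 12 is then not needed.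

Step 12. The silyl triflate may ionise the allylic bis-aryl ketal, with loss of the flavan phenol and collapse to a 4-silyloxyflavylium ion, or elimination may occur during enolisation. The fallback sets out from 17 and avoids any enol silane: palladium-catalysed intramolecular α-arylation of the ketone by the C8'' bromide (Pd(OAc)2, P(t-Bu)3, K3PO4, PhMe, 70 °C), the standard ring closure of ketones tethered to an ortho-haloarene, run with an insoluble weak base so that the enolate is engaged on palladium as it forms. It closes the same C3–C8'' bond with the same forced cis fusion and comes back to the route at 21, passing over 18, 19 and 20 (new compound: none F0).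

Step 13. The aryl radical may be reduced before it cyclises, may attack ring B at the ipso carbon with aryl migration, or the enol-ether ketal may ionise thermally at 80 °C. The fallback sets out from 18 and replaces the radical by a two-electron closure: palladium-catalysed arylation of the silyl enol ether in the presence of Bu3SnF (Pd2(dba)3, P(t-Bu)3, PhMe, 80 °C), an enol-silane arylation that runs through a tin enolate. It forms the C3–C8'' bond and delivers the ketone directly, coming back to the route at 21 (new compound: none F0).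

**Further compounds**

F1 | step 11 | (2S)-5,7-bis(benzyloxy)-2-[4-(benzyloxy)phenyl]-2-{[(2R)-5-(benzyloxy)-2-[4-(benzyloxy)phenyl]-8-bromochroman-7-yl]oxy}-4-[(tert-butyldimethylsilyl)oxy]-2H-chromene (C2 epimer of 18) | CC(C)(C)[Si](C)(C)OC1=C[C@@](c2ccc(OCc3ccccc3)cc2)(Oc2cc(OCc3ccccc3)c3CC[C@H](c4ccc(OCc5ccccc5)cc4)Oc3c2Br)Oc2cc(OCc3ccccc3)cc(OCc3ccccc3)c12
F0 | step 12 | none | none
F0 | step 13 | none | none
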